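- larch: starting material 0.61 M; partner 1.6 M; run made earlier
- flask: starting material 0.61 M; partner 2.44 M; time 20 min

- larch (time / min: starting material / %, first product / %): 0.833: 78.0, 10.7; 2.50: 52.3, 8.1; 4.00: 38.9, 6.4; 6.00: 28.9, 4.5; 10.0: 18.2, 3.6; 12.0: 15.8, 3.4

(readings scatter by 0.3 percentage points)



- the starting material standing at 20 min, as a percentage of the starting material charged
- the first product standing at 20 min, as a percentage of the starting material charged
- the bis adduct standing at 20 min, as a percentage of the starting material charged
- the triple product standing at 20 min, as a percentage of the starting material charged

Read the larch run at 0.833 min. Starting material stands at 78.0%, and its pseudo-first-order rate, divided by c(partner) as charged, gives k = 0.186 L mol⁻¹ min⁻¹. Read it again between 10.0 min and 12.0 min. The rate is now 0.0707 min⁻¹, so this reading puts c(partner) near 0.379 M.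

Suppose two rates compete for each partner molecule: k·c(starting material), and λ, a steady first-order loss by other routes. Take their equality as the zero of the scale, at c(starting material) = κ = λ/k. Dividing one rate by the other gives a ledger: partner spent = starting material spent + κ·ln(charged/left). The larch readings, with their scatter, make κ 0.402 M. This crossover concentration gives λ = 0.0750 min⁻¹.

The flask charges 0.61 M, more than κ, so in my reckoning starting material takes partner faster than the other routes at first. I let the 1.83 M of partner beyond it decay at λ. By 20 min that reckoning spends 1.42 M. Divided by κ, this amount is the exponent of the decay of starting material, so I reckon 2.92% starting material in the flask.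

The forecast says 1.2% starting material, 0.3% first product, 26% bis adduct and 72% triple product, with “the rest is mostly triple product”.

The flask gives 2.42% starting material, 3.14% first product, 3.63% bis adduct and 15.4% triple product, and the isomer of the product holds 75.4%.

    partner + bis adduct → triple product (k = 0.00300 L mol⁻¹ s⁻¹)
    partner → decomposed reagent (k = 0.00120 s⁻¹)
    partner + first product → bis adduct (k = 0.00270 L mol⁻¹ s⁻¹)
    starting material + partner → first product (k = 0.00340 L mol⁻¹ s⁻¹)
    first product ⇌ isomer of the product (K = 24.0, k = 0.0280 s⁻¹)

With 2.42% left, your ledger books 2.09 M of partner spent in the flask, which actually spent 2.12 M. Now take the neighbour flask, the same in partner and time but charged with 1.5 M of starting material. Its partner excess is 0.940 M, and the same reckoning gives 16.3%. The neighbour flask holds 12.0% of starting material, with 3.3% of its partner left.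

(The readings were generated by integration from invented constants.)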